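## Retrosynthetic overview
1. The endgame is global desilylation, oxidation of C5-OH to the ketone, and Z-selective semi-reduction of a C8≡C9 enyne. The 20-membered ring is closed last at C7–C8 by Sonogashira coupling, after the C1–O19 ester is made.
2. The C13–C14 bond comes from transfer of a Z-alkenyl (C8–C13) trifluoroborate to the oxocarbenium ion of a lactol acetate.
3. The THF ring is formed first, as a γ-lactone, by 1,3-anti reduction and lactonisation of the C18–C19 syn-aldol of an ethyl ketone with an L-rhamnal-derived enal (C19–C24).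
4. Key bond C16–C17: an NHC-generated propionyl-anion equivalent (from propanal) adds to the β-carbon of methyl 2-methoxyacrylate. This gives the 1,4-dioxygenated C14–C17 unit, the OMe group and C15 in one catalytic step.
5. C11–C13 and C5–C7 both come from propargyl alcohol: anti-carbomagnesiation gives 12Z and syn-carboalumination gives 6E. C11 is set by Cu-catalysed propargylation, C4 by crotylboration, and 2Z by Still–Gennari olefination. Ring order: THF (step 6), then macrolactone (step 23).

Assumption: maltepolide numbering is used (C1 = lactone C=O, C24 = side-chain CH3; TBS = tert-butyldimethylsilyl, TES = triethylsilyl); the SMILES is read as 2Z,6E,8Z,12Z,20E and 4S,11R,14S,15S,17R,18R,19R,22R,23S; in steps 1, 5 and 17 the chiral catalyst or reagent antipode named is the one expected by analogy, and its mirror image is equally available; step 10 calls for the ligand antipode that gives 21.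

## Route

Step 1
Reactants: 1 propanal; 2 methyl 2-methoxyacrylate
Product: 4 methyl (2S)-2-methoxy-4-oxohexanoate (C14–C18), via Breslow enaminol 3 (not isolated)
Conditions: (S)-5-benzyl-2-mesityl-5,6-dihydro-8H-[1,2,4]triazolo[3,4-c][1,4]oxazin-2-ium chloride (10 mol %), KOt-Bu (8 mol %), toluene, 0 °C → rt, slow addition of 1
Reagents that add atoms: none
Why: Proposed new method: the carbene turns propanal into enaminol 3, an acyl-anion equivalent whose former carbonyl carbon (C17) adds to the equally electrophilic β-carbon (C16) of the captodative acrylate, and the resulting ester enolate is protonated by internal O–H transfer inside the chiral pocket to set C15 as S; the closest known reaction type is the enantioselective intermolecular Stetter reaction of aldehydes with 2-amidoacrylates, where the stereocentre is also set by protonation, together with Stetter reactions of enolisable aliphatic aldehydes.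

Step 2
Reactants: 5 3,4-di-O-acetyl-L-rhamnal
Product: 6 (2E,4R,5S)-4-acetoxy-5-hydroxyhex-2-enal
Conditions: HgSO4 (2 mol %), 5 mM aq H2SO4, 1,4-dioxane, rt
Reagents that add atoms: water O
Why: Perlin hydrolysis (Hg(II)-catalysed hydration of the glycal, ring opening, loss of the C3 acetate) gives the E-enal and carries C22 and C23 over unchanged from L-rhamnose.

Step 3
Reactants: 6 (2E,4R,5S)-4-acetoxy-5-hydroxyhex-2-enal
Product: 7 (2E,4R,5S)-4,5-dihydroxyhex-2-enal
Conditions: K2CO3 (0.1 equiv), MeOH, 0 °C, 20 min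
Reagents that add atoms: none
Why: Zemplén-type transesterification of the hydroxyl-assisted allylic acetate is faster at 0 °C than any irreversible reaction of the enal, and it touches no stereocentre.

Step 4
Reactants: 7 (2E,4R,5S)-4,5-dihydroxyhex-2-enal
Product: 8 (2E,4R,5S)-4,5-bis(tert-butyldimethylsilyloxy)hex-2-enal (C19–C24)
Conditions: TBSOTf (2.4 equiv), 2,6-lutidine, CH2Cl2, –78 → 0 °C
Reagents that add atoms: tert-butyldimethylsilyl triflate CC(C)(C)[Si](C)(C)OS(=O)(=O)C(F)(F)F
Why: Silyl triflate silylation under non-nucleophilic base protects both secondary alcohols without enolising or adding to the enal.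

Step 5
Reactants: 4 methyl (2S)-2-methoxy-4-oxohexanoate; 8 bis-TBS enal
Product: 10 methyl (2S,5S,6R,7E,9R,10S)-9,10-bis(TBSO)-6-hydroxy-2-methoxy-5-methyl-4-oxoundec-7-enoate (C14–C24 syn-aldol), via (Z)-enol diisopinocampheylborinate 9 (not isolated)
Conditions: (–)-Ipc2BOTf, i-Pr2NEt, CH2Cl2, –78 °C; 8, –78 → –20 °C; H2O2, MeOH, pH 7 buffer
Reagents that add atoms: none
Why: In this Paterson boron aldol the very bulky borane and hindered amine enolise the unbranched ethyl side rather than the β-branched C16 methylene to give Z-enolate 9, whose Zimmerman–Traxler chair gives the 18,19-syn aldol, and the Ipc ligands direct attack to the Si face of the enal to set C18 and C19.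

Step 6
Reactants: 10 C14–C24 syn-aldol
Product: 12 (3S,5R)-5-[(2S,3R,4E,6R,7S)-6,7-bis(TBSO)-3-hydroxyoct-4-en-2-yl]-3-methoxyoxolan-2-one (γ-lactone; free C19-OH), via 17,19-anti diol ester 11 (not isolated)
Conditions: Me4NBH(OAc)3, MeCN–AcOH, –25 °C; work-up, then PPTS (cat.), CH2Cl2, rt
Reagents that add atoms: none
Why: In the Evans–Saksena reduction the boron bound to C19-OH delivers hydride internally to give the 17,19-anti diol (C17 = R), and only C17-OH can close a five-membered lactone on the C14 ester, which forms the first ring and leaves C19-OH differentiated.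

Step 7
Reactants: 12 γ-lactone
Product: 14 (3S,5R)-5-[(2R,3R,4E,6R,7S)-3-acetoxy-6,7-bis(TBSO)oct-4-en-2-yl]-3-methoxyoxolan-2-yl acetate (C14,C19-bis-acetate; both C14 anomers), via bis(diisobutylaluminium) lactol alkoxide 13 (not isolated)
Conditions: DIBAL-H (2.3 equiv), CH2Cl2, –78 °C; then pyridine, DMAP, Ac2O, –78 → –20 °C
Reagents that add atoms: acetic anhydride CC(=O)OC(C)=O
Why: In the Rychnovsky reductive acetylation the stable aluminium hemiacetal is trapped in situ as the α-acetoxy ether, and the C19 aluminium alkoxide is acetylated in the same operation, so its protection costs no extra step.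

Step 8
Reactants: 15 propargyl alcohol
Product: 17 (Z)-3-iodo-2-methylprop-2-en-1-ol, via cyclic (Z)-alkenylmagnesium alkoxide 16 (not isolated)
Conditions: MeMgBr (2.5 equiv), CuI (10 mol %), THF, –10 °C → rt; I2, –30 °C
Reagents that add atoms: methylmagnesium bromide C[Mg]Br; iodine II
Why: Alkoxide-directed Cu-catalysed anti-carbomagnesiation puts methyl on C12 and magnesium on C13 cis to the CH2O group in chelate 16, and iodinolysis with retention fixes the 12Z geometry.

Step 9
Reactants: 17 (Z)-3-iodo-2-methylprop-2-en-1-ol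
Product: 18 (Z)-3-iodo-2-methylprop-2-enal
Conditions: activated MnO2, CH2Cl2, rt, dark; used at once
Reagents that add atoms: none
Why: Neutral heterogeneous MnO2 allylic oxidation gives the enal without the acid or light that would isomerise the Z-alkene.

Step 10
Reactants: 18 (Z)-3-iodo-2-methylprop-2-enal; 19 3-(trimethylsilyl)prop-2-ynylboronic acid pinacol ester
Product: 21 (1Z,3R)-1-iodo-2-methyl-6-(trimethylsilyl)hex-1-en-5-yn-3-ol (C8–C13), via O-pinacolboryl ester 20 (not isolated)
Conditions: Cu(O2C-i-Pr)2 (5 mol %), LiOt-Bu (5 mol %), MeO-BIBOP (6 mol %), THF, –30 °C; aq NH4Cl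
Reagents that add atoms: none
Why: In this copper-catalysed asymmetric propargylation, B-to-Cu exchange gives a chiral allenylcopper that adds by SE2′ to the Re face of the enal, which sets C11 as R and gives only the homopropargylic alcohol.

Step 11
Reactants: 21 homopropargylic alcohol
Product: 22 (1Z,3R)-3-(tert-butyldimethylsilyloxy)-1-iodo-2-methyl-6-(trimethylsilyl)hex-1-en-5-yne
Conditions: TBSOTf, 2,6-lutidine, CH2Cl2, –78 °C
Reagents that add atoms: tert-butyldimethylsilyl triflate CC(C)(C)[Si](C)(C)OS(=O)(=O)C(F)(F)F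
Why: Standard silylation protects C11-OH with the same group as C22/C23, so that one final operation removes all three.

Step 12
Reactants: 22 TBS-protected Z-vinyl iodide
Product: 25 potassium (1Z,3R)-[3-(TBSO)-2-methyl-6-(trimethylsilyl)hex-1-en-5-yn-1-yl]trifluoroborate, via Z-alkenyllithium 23 (not isolated), via lithium alkenyltrimethoxyborate 24 (not isolated)
Conditions: t-BuLi (2.1 equiv), Et2O, –78 °C; B(OMe)3 at once, –78 → 0 °C; aq KHF2, MeOH, 0 °C
Reagents that add atoms: trimethyl borate COB(OC)OC; potassium hydrogen difluoride [K+].[F-].F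
Why: Iodine–lithium exchange, borylation and fluoride exchange all proceed with retention at sp2 carbon, the immediate borate quench in Et2O at –78 °C outruns a retro-[1,4]-Brook silyl shift in the cis-silyloxy alkenyllithium, the silylated alkyne carries no acidic proton, and alkynyl-TMS and TBS groups tolerate brief KHF2 treatment.

Step 13
Reactants: 14 bis-acetate; 25 potassium Z-alkenyltrifluoroborate
Product: 28 C8–C24 2-alkenyl-THF (14S; 12Z; C19-OAc; C8-TMS; TBS ethers at C11/C22/C23), via Z-alkenyldifluoroborane 26 (not isolated), via five-ring oxocarbenium ion 27 (not isolated)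
Conditions: BF3·OEt2 (3 equiv), MeCN–CH2Cl2, –40 → 0 °C
Reagents that add atoms: none
Why: In this C-glycosylation with an organotrifluoroborate (known for furanosyl donors), BF3 unmasks 26 and ionises the anomeric acetate to 27, and the alkenyl group is transferred with retention of Z geometry to the inside face of the envelope that holds the C15 methoxy group pseudo-equatorial (Woerpel model), which is also the face anti to the C17 side chain, so C14 is set 14,15-cis and 14,17-trans.

Step 14
Reactants: 28 C8–C24 acetate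
Product: 29 C8–C24 alcohol (free C19-OH; terminal C8 alkyne; TBS ethers at C11/C22/C23)
Conditions: K2CO3, MeOH, rt
Reagents that add atoms: none
Why: Methanolysis removes the C19 acetate and the alkynyl TMS group in one operation while the three secondary TBS ethers are inert.

Step 15
Reactants: 15 propargyl alcohol
Product: 31 (E)-3-iodo-2-methylprop-2-en-1-ol, via (E)-alkenylalane 30 (not isolated)
Conditions: Me3Al (3 equiv), Cp2ZrCl2 (25 mol %), CH2Cl2, 0 °C → rt; I2, THF, –30 °C
Reagents that add atoms: trimethylaluminium C[Al](C)C; iodine II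
Why: Negishi Zr-catalysed syn-carboalumination places methyl on C6 and aluminium on C7 trans to the CH2O group, and iodinolysis with retention fixes the 6E geometry.

Step 16
Reactants: 31 (E)-3-iodo-2-methylprop-2-en-1-ol
Product: 32 (E)-3-iodo-2-methylprop-2-enal
Conditions: activated MnO2, CH2Cl2, rt
Reagents that add atoms: none
Why: MnO2 allylic oxidation stops cleanly at the enal and leaves the vinyl iodide untouched.

Step 17
Reactants: 32 (E)-3-iodo-2-methylprop-2-enal; 33 (E)-crotylboronic acid pinacol ester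
Product: 35 (1E,3S,4S)-1-iodo-2,4-dimethylhexa-1,5-dien-3-ol (C3–C7), via O-pinacolboryl ester 34 (not isolated)
Conditions: (S)-TRIP phosphoric acid (5 mol %), 4 Å MS, toluene, –30 °C; aqueous work-up
Reagents that add atoms: none
Why: In this chiral-phosphoric-acid-catalysed crotylboration the closed chair transition state turns the E-crotyl geometry into the 4,5-anti relationship, and the (S)-acid directs attack to the Si face of the aldehyde, which sets C4 in its final configuration and C5 as a temporary S carbinol.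

Step 18
Reactants: 35 anti homoallylic alcohol
Product: 36 (1E,3S,4S)-1-iodo-2,4-dimethyl-3-(triethylsilyloxy)hexa-1,5-diene
Conditions: TESCl, imidazole, CH2Cl2, 0 °C
Reagents that add atoms: chlorotriethylsilane CC[Si](Cl)(CC)CC
Why: A TES ether is chosen because it can later be removed in the presence of secondary TBS ethers, which singles out C5 for oxidation.

Step 19
Reactants: 36 TES ether
Product: 38 (2R,3S,4E)-5-iodo-2,4-dimethyl-3-(triethylsilyloxy)pent-4-enal, via terminal 1,2-diol 37 (not isolated)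
Conditions: OsO4 (2 mol %), NaIO4 (4 equiv), 2,6-lutidine, dioxane–H2O, rt
Reagents that add atoms: osmium tetroxide O=[Os](=O)(=O)=O; sodium periodate [Na+].[O-]I(=O)(=O)=O
Why: In the Johnson–Lemieux cleavage the monosubstituted alkene is dihydroxylated much faster than the hindered, electron-poor iodoalkene, and lutidine buffering prevents epimerisation of the new α-chiral aldehyde.

Step 20
Reactants: 38 aldehyde; 39 ethyl 2-[bis(2,2,2-trifluoroethoxy)phosphoryl]propanoate
Product: 41 ethyl (2Z,4S,5S,6E)-7-iodo-2,4,6-trimethyl-5-(triethylsilyloxy)hepta-2,6-dienoate, via potassium phosphonate anion 40 (not isolated)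
Conditions: KHMDS, 18-crown-6, THF, –78 °C
Reagents that add atoms: none
Why: In the Still–Gennari olefination, fast irreversible collapse of the kinetic adduct of the electron-poor phosphonate under dissociating conditions gives the 2Z trisubstituted enoate, and the preformed anion does not epimerise C4 at –78 °C.

Step 21
Reactants: 41 ethyl Z-enoate
Product: 42 (2Z,4S,5S,6E)-7-iodo-2,4,6-trimethyl-5-(triethylsilyloxy)hepta-2,6-dienoic acid (C1–C7)
Conditions: LiOH, THF–MeOH–H2O, rt → 40 °C; 1 M HCl to pH 4–5, 0 °C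
Reagents that add atoms: lithium hydroxide [Li+].[OH-]
Why: Saponification leaves the alkene geometries, the vinyl iodide and the base-stable TES ether intact, and the protected C5 oxygen cannot lactonise onto the Z-acid.

Step 22
Reactants: 29 C8–C24 alcohol; 42 C1–C7 acid
Product: 44 seco ester (C19–O–C1 ester; C7 vinyl iodide; C8 terminal alkyne), via Yamaguchi mixed anhydride 43 (not isolated)
Conditions: 2,4,6-trichlorobenzoyl chloride, Et3N, THF; then 29, DMAP, toluene, rt
Reagents that add atoms: none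
Why: In the Yamaguchi esterification the only free hydroxyl (C19-OH) is acylated with retention at C19, and the α-methyl group of the Z-enoate suppresses addition–elimination isomerisation by DMAP.

Step 23
Reactants: 44 seco ester
Product: 45 20-membered macrocyclic 6E-en-8-yne
Conditions: Pd(PPh3)4 (10 mol %), CuI (20 mol %), i-Pr2NH, degassed THF, 1 mM, slow addition, rt
Reagents that add atoms: none
Why: The Sonogashira macrocyclisation closes the second ring at C7–C8 with retention of the 6E geometry under mild amine conditions, to which C4 is inert because C5 is still a silyl ether.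

Step 24
Reactants: 45 macrocyclic enyne
Product: 46 macrocyclic (6E,8Z)-diene
Conditions: Zn(Cu/Ag), MeOH–H2O, rt
Reagents that add atoms: none
Why: The Boland reduction delivers two hydrogens cis only to the conjugated (activated) alkyne, which gives the 8Z alkene without touching the isolated alkenes, the enoate or the silyl ethers.

Step 25
Reactants: 46 macrocyclic diene
Product: 47 C5 alcohol (5S; C11/C22/C23 still TBS ethers)
Conditions: HF·pyridine, excess pyridine, THF, –10 °C
Reagents that add atoms: none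
Why: Buffered fluoride cleaves the TES ether far faster than secondary TBS ethers and is too weakly acidic to ionise the dienylic carbinol.

Step 26
Reactants: 47 C5 alcohol
Product: 48 11,22,23-tris-O-TBS maltepolide D (C5 ketone)
Conditions: Dess–Martin periodinane, NaHCO3, CH2Cl2, 0 °C → rt
Reagents that add atoms: none
Why: The buffered, essentially neutral Dess–Martin oxidation installs the dienone only now, so the doubly activated C4-H is exposed to a single further step.

Step 27
Reactants: 48 tris-TBS maltepolide D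
Product: 49 maltepolide D
Conditions: HF·pyridine, THF, 0 °C → rt (plastic vessel)
Reagents that add atoms: none
Why: Mildly acidic global desilylation frees C11-, C22- and C23-OH without base, so C4, the 2Z enoate and the lactone survive.

## Compound list
1 | propanal | CCC=O | starting material
2 | methyl 2-methoxyacrylate | C=C(OC)C(=O)OC | starting material
3 | Breslow enaminol (propionyl-anion equivalent from propanal and the triazolylidene) | CCC(O)=C1N(c2c(C)cc(C)cc2C)N=C2COC[C@H](Cc3ccccc3)N12 | intermediate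
4 | methyl (2S)-2-methoxy-4-oxohexanoate | CCC(=O)C[C@H](OC)C(=O)OC | intermediate
5 | 3,4-di-O-acetyl-L-rhamnal | C[C@@H]1OC=C[C@H](OC(C)=O)[C@H]1OC(C)=O | starting material
6 | (2E,4R,5S)-4-acetoxy-5-hydroxyhex-2-enal | O=C/C=C/[C@@H](OC(C)=O)[C@H](C)O | intermediate
7 | (2E,4R,5S)-4,5-dihydroxyhex-2-enal | O=C/C=C/[C@@H](O)[C@H](C)O | intermediate
8 | (2E,4R,5S)-4,5-bis(TBSO)hex-2-enal | O=C/C=C/[C@@H](O[Si](C)(C)C(C)(C)C)[C@H](C)O[Si](C)(C)C(C)(C)C | intermediate
9 | (Z)-enol diisopinocampheylborinate of 4 | C/C=C(\OB([C@@H]1C[C@@H]2C[C@H]([C@H]1C)C2(C)C)[C@@H]1C[C@@H]2C[C@H]([C@H]1C)C2(C)C)C[C@H](OC)C(=O)OC | intermediate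
10 | C14–C24 syn-aldol (keto ester) | COC(=O)[C@@H](OC)CC(=O)[C@@H](C)[C@H](O)/C=C/[C@@H](O[Si](C)(C)C(C)(C)C)[C@H](C)O[Si](C)(C)C(C)(C)C | intermediate
11 | 17,19-anti diol ester, methyl (2S,4R,5R,6R,7E,9R,10S)-9,10-bis(TBSO)-4,6-dihydroxy-2-methoxy-5-methylundec-7-enoate | COC(=O)[C@@H](OC)C[C@@H](O)[C@@H](C)[C@H](O)/C=C/[C@@H](O[Si](C)(C)C(C)(C)C)[C@H](C)O[Si](C)(C)C(C)(C)C | intermediate
12 | α-methoxy-γ-lactone, free C19-OH | CO[C@H]1C[C@H]([C@@H](C)[C@H](O)/C=C/[C@@H](O[Si](C)(C)C(C)(C)C)[C@H](C)O[Si](C)(C)C(C)(C)C)OC1=O | intermediate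
13 | bis(diisobutylaluminium) alkoxide of the lactol | CO[C@H]1C[C@H]([C@@H](C)[C@H](O[Al](CC(C)C)CC(C)C)/C=C/[C@@H](O[Si](C)(C)C(C)(C)C)[C@H](C)O[Si](C)(C)C(C)(C)C)OC1O[Al](CC(C)C)CC(C)C | intermediate
14 | C14,C19-bis-acetate (anomers) | CO[C@H]1C[C@H]([C@@H](C)[C@H](OC(C)=O)/C=C/[C@@H](O[Si](C)(C)C(C)(C)C)[C@H](C)O[Si](C)(C)C(C)(C)C)OC1OC(C)=O | intermediate
15 | propargyl alcohol | C#CCO | starting material
16 | cyclic (Z)-alkenylmagnesium alkoxide | CC1=C[Mg]OC1 | intermediate
17 | (Z)-3-iodo-2-methylprop-2-en-1-ol | I/C=C(/C)CO | intermediate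
18 | (Z)-3-iodo-2-methylprop-2-enal | I/C=C(/C)C=O | intermediate
19 | 3-(trimethylsilyl)prop-2-ynylboronic acid pinacol ester | C[Si](C)(C)C#CCB1OC(C)(C)C(C)(C)O1 | starting material
20 | O-pinacolboryl ester of 21 | I/C=C(/C)[C@H](OB1OC(C)(C)C(C)(C)O1)CC#C[Si](C)(C)C | intermediate
21 | (1Z,3R)-1-iodo-2-methyl-6-(trimethylsilyl)hex-1-en-5-yn-3-ol | I/C=C(/C)[C@H](O)CC#C[Si](C)(C)C | intermediate
22 | TBS ether of 21 | I/C=C(/C)[C@H](O[Si](C)(C)C(C)(C)C)CC#C[Si](C)(C)C | intermediate
23 | Z-alkenyllithium | [Li]/C=C(/C)[C@H](O[Si](C)(C)C(C)(C)C)CC#C[Si](C)(C)C | intermediate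
24 | lithium alkenyltrimethoxyborate | [Li+].CO[B-](OC)(OC)/C=C(/C)[C@H](O[Si](C)(C)C(C)(C)C)CC#C[Si](C)(C)C | intermediate
25 | potassium Z-alkenyltrifluoroborate (C8–C13) | [K+].F[B-](F)(F)/C=C(/C)[C@H](O[Si](C)(C)C(C)(C)C)CC#C[Si](C)(C)C | intermediate
26 | Z-alkenyldifluoroborane | FB(F)/C=C(/C)[C@H](O[Si](C)(C)C(C)(C)C)CC#C[Si](C)(C)C | intermediate
27 | five-ring oxocarbenium ion (C14=O+) | CO[C@H]1C[C@H]([C@@H](C)[C@H](OC(C)=O)/C=C/[C@@H](O[Si](C)(C)C(C)(C)C)[C@H](C)O[Si](C)(C)C(C)(C)C)[O+]=C1 | intermediate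
28 | C8–C24 2-alkenyl-THF, C19-OAc, C8-TMS | CO[C@H]1C[C@H]([C@@H](C)[C@H](OC(C)=O)/C=C/[C@@H](O[Si](C)(C)C(C)(C)C)[C@H](C)O[Si](C)(C)C(C)(C)C)O[C@H]1/C=C(/C)[C@H](O[Si](C)(C)C(C)(C)C)CC#C[Si](C)(C)C | intermediate
29 | C8–C24 alcohol, terminal alkyne | CO[C@H]1C[C@H]([C@@H](C)[C@H](O)/C=C/[C@@H](O[Si](C)(C)C(C)(C)C)[C@H](C)O[Si](C)(C)C(C)(C)C)O[C@H]1/C=C(/C)[C@H](O[Si](C)(C)C(C)(C)C)CC#C | intermediate
30 | (E)-alkenylalane | C[Al](C)OC/C(C)=C/[Al](C)C | intermediate
31 | (E)-3-iodo-2-methylprop-2-en-1-ol | OC/C(C)=C/I | intermediate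
32 | (E)-3-iodo-2-methylprop-2-enal | O=C/C(C)=C/I | intermediate
33 | (E)-crotylboronic acid pinacol ester | C/C=C/CB1OC(C)(C)C(C)(C)O1 | starting material
34 | O-pinacolboryl ester of 35 | C=C[C@H](C)[C@H](OB1OC(C)(C)C(C)(C)O1)/C(C)=C/I | intermediate
35 | (1E,3S,4S)-1-iodo-2,4-dimethylhexa-1,5-dien-3-ol | C=C[C@H](C)[C@H](O)/C(C)=C/I | intermediate
36 | TES ether of 35 | C=C[C@H](C)[C@H](O[Si](CC)(CC)CC)/C(C)=C/I | intermediate
37 | terminal 1,2-diol (epimers at the new carbinol) | OCC(O)[C@H](C)[C@H](O[Si](CC)(CC)CC)/C(C)=C/I | intermediate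
38 | (2R,3S,4E)-5-iodo-2,4-dimethyl-3-(triethylsilyloxy)pent-4-enal | O=C[C@H](C)[C@H](O[Si](CC)(CC)CC)/C(C)=C/I | intermediate
39 | ethyl 2-[bis(2,2,2-trifluoroethoxy)phosphoryl]propanoate | CCOC(=O)C(C)P(=O)(OCC(F)(F)F)OCC(F)(F)F | starting material
40 | potassium phosphonate anion | [K+].CCOC(=O)[C-](C)P(=O)(OCC(F)(F)F)OCC(F)(F)F | intermediate
41 | ethyl (2Z,4S,5S,6E)-7-iodo-2,4,6-trimethyl-5-(TESO)hepta-2,6-dienoate | CCOC(=O)/C(C)=C\[C@H](C)[C@H](O[Si](CC)(CC)CC)/C(C)=C/I | intermediate
42 | (2Z,4S,5S,6E)-7-iodo-2,4,6-trimethyl-5-(TESO)hepta-2,6-dienoic acid | OC(=O)/C(C)=C\[C@H](C)[C@H](O[Si](CC)(CC)CC)/C(C)=C/I | intermediate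
43 | Yamaguchi mixed anhydride (2,4,6-trichlorobenzoic anhydride of 42) | O=C(OC(=O)/C(C)=C\[C@H](C)[C@H](O[Si](CC)(CC)CC)/C(C)=C/I)c1c(Cl)cc(Cl)cc1Cl | intermediate
44 | seco ester | CO[C@H]1C[C@H]([C@@H](C)[C@H](OC(=O)/C(C)=C\[C@H](C)[C@H](O[Si](CC)(CC)CC)/C(C)=C/I)/C=C/[C@@H](O[Si](C)(C)C(C)(C)C)[C@H](C)O[Si](C)(C)C(C)(C)C)O[C@H]1/C=C(/C)[C@H](O[Si](C)(C)C(C)(C)C)CC#C | intermediate
45 | macrocyclic 6E-en-8-yne | CO[C@H]1C[C@H]2O[C@H]1/C=C(/C)[C@H](O[Si](C)(C)C(C)(C)C)CC#C/C=C(\C)[C@@H](O[Si](CC)(CC)CC)[C@@H](C)/C=C(/C)C(=O)O[C@H](/C=C/[C@@H](O[Si](C)(C)C(C)(C)C)[C@H](C)O[Si](C)(C)C(C)(C)C)[C@@H]2C | intermediate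
46 | macrocyclic (6E,8Z)-diene | CO[C@H]1C[C@H]2O[C@H]1/C=C(/C)[C@H](O[Si](C)(C)C(C)(C)C)C/C=C\C=C(/C)[C@@H](O[Si](CC)(CC)CC)[C@@H](C)/C=C(/C)C(=O)O[C@H](/C=C/[C@@H](O[Si](C)(C)C(C)(C)C)[C@H](C)O[Si](C)(C)C(C)(C)C)[C@@H]2C | intermediate
47 | (5S)-C5 alcohol | CO[C@H]1C[C@H]2O[C@H]1/C=C(/C)[C@H](O[Si](C)(C)C(C)(C)C)C/C=C\C=C(/C)[C@@H](O)[C@@H](C)/C=C(/C)C(=O)O[C@H](/C=C/[C@@H](O[Si](C)(C)C(C)(C)C)[C@H](C)O[Si](C)(C)C(C)(C)C)[C@@H]2C | intermediate
48 | 11,22,23-tris-O-TBS maltepolide D | CO[C@H]1C[C@H]2O[C@H]1/C=C(/C)[C@H](O[Si](C)(C)C(C)(C)C)C/C=C\C=C(/C)C(=O)[C@@H](C)/C=C(/C)C(=O)O[C@H](/C=C/[C@@H](O[Si](C)(C)C(C)(C)C)[C@H](C)O[Si](C)(C)C(C)(C)C)[C@@H]2C | intermediate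
49 | maltepolide D | CO[C@H]1C[C@H]2O[C@H]1/C=C(/C)[C@H](O)C/C=C\C=C(/C)C(=O)[C@@H](C)/C=C(/C)C(=O)O[C@H](/C=C/[C@@H](O)[C@H](C)O)[C@@H]2C | target

## Totals
- Total step count: 27.
- Longest linear sequence: 14 steps, from 5 (steps 2–7, 13, 14, 22–27).

## Steps most likely to fail

**Step 1.** The captodative acrylate may be too poor an acceptor. Propanal may instead self-condense by benzoin or aldol pathways. The enantioselectivity of the protonation is unknown.

The fallback gives up the catalytic C16–C17 construction and takes C14–C17 and the C15 oxygen from the chiral pool. It carries over none of the numbered compounds (it replaces 1 and 2) and comes back at 4. L-malic acid F1 is condensed with 2,2-dimethoxypropane (PPTS) to the dioxolanone acid F2. Oxalyl chloride and catalytic DMF give the acid chloride F3. Iron-catalysed acylation of EtMgBr (Fe(acac)3, THF, –78 °C) gives the ethyl ketone F4. Acid-catalysed methanolysis opens the dioxolanone to the hydroxy keto ester F5, and MeI/Ag2O methylates the hydroxyl under non-basic conditions to give 4.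

**Step 13.** The Z-alkenylborane carries a bulky secondary silyloxy group cis to boron, so it may protodeboronate instead of transferring. BF3 may attack the silyl ethers or the allylic acetate. The C14 selectivity rests on a model.

The fallback sets out from 17 and 14 and comes back at 28. It gives up the convergent transfer of the whole C8–C13 unit and moves the fragment growth to the C10–C11 bond. Compound 17 is silylated to the primary TBS ether F6 and converted (t-BuLi; B(OMe)3; KHF2) into the small, unhindered alkenyltrifluoroborate F7. This is coupled with 14 to the C11–C24 allylic silyl ether F8. Buffered HF·pyridine frees only the primary allylic alcohol F9, and MnO2 gives the Z-enal F10. The C10–C11 bond and the C11 stereocentre are then made on the large fragment by the copper-catalysed propargylation with 19, which gives the homopropargylic alcohol F11. TBSOTf converts this into 28.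

**Step 23.** Oligomerisation, Glaser dimerisation, or competing ionisation of the allylic ester by Pd(0) may erode the macrocyclisation.

The fallback sets out from 29 and 41 and comes back at 45. It closes the ring at the ester C–O bond instead of at C7–C8. Intermolecular Sonogashira coupling of 29 with iodide 41 at normal concentration gives the enyne hydroxy ester F12. LiOH gives the seco acid F13, and Yamaguchi macrolactonisation onto C19-OH under high dilution gives 45.

## Further compounds
F1 | step 1 | L-malic acid | OC(=O)C[C@H](O)C(=O)O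
F2 | step 1 | (S)-2-(2,2-dimethyl-5-oxo-1,3-dioxolan-4-yl)acetic acid | CC1(C)O[C@@H](CC(=O)O)C(=O)O1
F3 | step 1 | (S)-2-(2,2-dimethyl-5-oxo-1,3-dioxolan-4-yl)acetyl chloride | CC1(C)O[C@@H](CC(=O)Cl)C(=O)O1
F4 | step 1 | (S)-2,2-dimethyl-5-(2-oxobutyl)-1,3-dioxolan-4-one | CC1(C)O[C@@H](CC(=O)CC)C(=O)O1
F5 | step 1 | methyl (2S)-2-hydroxy-4-oxohexanoate | CCC(=O)C[C@H](O)C(=O)OC
F6 | step 13 | (Z)-3-iodo-2-methylprop-2-enyl TBS ether | I/C=C(/C)CO[Si](C)(C)C(C)(C)C
F7 | step 13 | potassium (Z)-[3-(TBSO)-2-methylprop-1-enyl]trifluoroborate | [K+].F[B-](F)(F)/C=C(/C)CO[Si](C)(C)C(C)(C)C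
F8 | step 13 | C11–C24 2-alkenyl-THF, primary C11-OTBS, C19-OAc | CO[C@H]1C[C@H]([C@@H](C)[C@H](OC(C)=O)/C=C/[C@@H](O[Si](C)(C)C(C)(C)C)[C@H](C)O[Si](C)(C)C(C)(C)C)O[C@H]1/C=C(/C)CO[Si](C)(C)C(C)(C)C
F9 | step 13 | C11 primary allylic alcohol | CO[C@H]1C[C@H]([C@@H](C)[C@H](OC(C)=O)/C=C/[C@@H](O[Si](C)(C)C(C)(C)C)[C@H](C)O[Si](C)(C)C(C)(C)C)O[C@H]1/C=C(/C)CO
F10 | step 13 | C11 Z-enal | CO[C@H]1C[C@H]([C@@H](C)[C@H](OC(C)=O)/C=C/[C@@H](O[Si](C)(C)C(C)(C)C)[C@H](C)O[Si](C)(C)C(C)(C)C)O[C@H]1/C=C(/C)C=O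
F11 | step 13 | (11R)-homopropargylic alcohol, C8-TMS, C19-OAc | CO[C@H]1C[C@H]([C@@H](C)[C@H](OC(C)=O)/C=C/[C@@H](O[Si](C)(C)C(C)(C)C)[C@H](C)O[Si](C)(C)C(C)(C)C)O[C@H]1/C=C(/C)[C@H](O)CC#C[Si](C)(C)C
F12 | step 23 | open-chain enyne hydroxy ethyl ester | CO[C@H]1C[C@H]([C@@H](C)[C@H](O)/C=C/[C@@H](O[Si](C)(C)C(C)(C)C)[C@H](C)O[Si](C)(C)C(C)(C)C)O[C@H]1/C=C(/C)[C@H](O[Si](C)(C)C(C)(C)C)CC#C/C=C(\C)[C@@H](O[Si](CC)(CC)CC)[C@@H](C)/C=C(/C)C(=O)OCC
F13 | step 23 | enyne seco acid | CO[C@H]1C[C@H]([C@@H](C)[C@H](O)/C=C/[C@@H](O[Si](C)(C)C(C)(C)C)[C@H](C)O[Si](C)(C)C(C)(C)C)O[C@H]1/C=C(/C)[C@H](O[Si](C)(C)C(C)(C)C)CC#C/C=C(\C)[C@@H](O[Si](CC)(CC)CC)[C@@H](C)/C=C(/C)C(=O)O
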